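The numbers in the tables were computed for an exercise; noise was put on by code.

The vessel is closed, stirred and held at one temperature, so whatever free monomer you lose stays inside as something else.

| flask | free monomer | pre-initiator | remark | time |
|---|---|---|---|---|
| maple | 2 M | 50 mM | run made earlier |  |
| alder | 2 M | 200 mM | run made earlier |  |
| elm | 3 M | 100 mM | run made earlier |  |
| green | 2.0 M | 100 mM |  | 2.5 min |
| amber | 2.0 M | 100 mM |  | 8.0 min |

- maple (time / min: monomer in chains / %, free monomer / %): 0.200: 1.9, 91.3; 0.667: 1.4, 71.1; 1.00: 1.6, 63.2; 1.50: 3.0, 46.2; 2.50: 4.1, 26.8; 3.00: 4.9, 21.3
- alder (time / min: monomer in chains / %, free monomer / %): 0.200: 0.1, 91.3; 0.667: 2.8, 70.2; 1.00: 5.0, 58.5; 1.50: 8.3, 41.3; 2.50: 16.6, 21.3; 3.00: 19.3, 14.8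
- elm (time / min: monomer in chains / %, free monomer / %): 0.667: 2.2, 72.1; 1.33: 4.8, 49.8; 2.00: 10.5, 31.1; 2.50: 12.2, 23.8; 3.00: 11.8, 17.4

(standard deviation of a reading: 1 percentage point)

1. which of the two ends with the longer chains by the average number of monomer units in a chain (chains begun, living or dead) ("neither" if they lie within 10%) (green / amber / neither)
2. average number of monomer units in a chain (chains begun, living or dead) at the end, green
3. average number of monomer units in a chain (chains begun, living or dead) at the end, amber

Hold the last rows of maple and alder against each other, both at 3.00 min. The pre-initiator differs by a factor of 4.00 and the monomer in chains, as read, by 3.94, while c(free monomer) reads 21.3% in maple and 14.8% in alder. Chains took 6.23% of the monomer lost in maple and 22.7% in alder, so the remainder went another way.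

Now read each last row as a first-order fall. Maple gives 0.515 /min and alder gives 0.637 /min, a faster fall. My own reckoning interpolates in pre-initiator between them and gets, for 100 mM, the loss constant 0.556 /min. Multiplied by the time, it counts the lifetimes of free monomer a flask has used.

By this count green has used 1.39 lifetimes, which leaves an estimated 24.9%. Amber has the same charge and by this count has used 4.45, which leaves an estimated 1.17%. So you have an estimate of how far each flask has got, but the runs show no chain count, and my count gives no length.

The forecast does give lengths: amber longer, green 6 (2 to 20), amber 9 (3.3 to 30). It adds, “The absolute chain count is a guess”.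

    free monomer + living end → monomer in chains + living end, rate k1*[living end]*[free monomer] (k = 0.390 /M/s)
    free monomer + initiator → living end + monomer in chains (k = 0.00230 /M/s)
    free monomer → uncatalysed product (k = 0.00790 /s)
    pre-initiator ⇌ initiator (K = 0.300, k = 0.00910 /s)

The simulation also answers amber, with chains averaging 27.8 in green and 36.1 in amber, which is 4.63 and 4.01 times the forecast. Where the forecast guessed 25 to 30 mM of chains for green, green holds 0.00621 M of living ends at 2.50 min. Green keeps 25% free monomer, and amber keeps 0.66% of it, the limiting reagent there. Now take green read at 1.0 min instead. The same constant counts 0.556 lifetimes and leaves 57.3%. That reading holds 60.4% free monomer and 2.09% monomer in chains, and its chains average 15.0.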